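## Retrosynthetic overview

1. Feature: ring D (C13–C14=C15–O–C16) is the oxetane C13/C14/O/C16 with the single carbon C15 inserted into its C14–O bond. Without C15, the spiro carbon C13 shared by rings C and D is not stereogenic.
2. Endgame: the C14=C15 enol ether comes from a C15 carboxylate, by decarboxylative acetoxylation and then loss of AcOH toward C14, the only β-hydrogens.
3. Key disconnection: O–C15 and C14–C15. A copper carbenoid is captured by the C13 spiro-oxetane, and the oxonium ylide undergoes a 1,2-shift of the methylene syn to C10.
4. Oxetane precursor: 6β-acetate from the C6 ketone. Ring B comes from C9–C10 radical closure (C9=C11 enol ether onto the C5=C10 enone). C8–C9 comes from asymmetric 1,4-addition of an achiral spiro dihydrofuranyl boronate to β-damascone.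
5. Ring order: oxetane (bought) → ring C → ring A (bought, joined at C8–C9) → ring B → ring D.

Key step: step 8

Assumption: labdane numbering and ring letters A–D are used. The ligand antipodes in steps 4 and 8 are those predicted by the accepted models, and the mirror-image ligands are commercial should the sense prove opposite.

## Route

Step 1
Reactants: 1 oxetan-3-one; 2 propargyl bromide
Product: 4 3-(prop-2-yn-1-yl)oxetan-3-ol, via allenylzinc bromide 3 (not isolated)
Conditions: Zn dust (activated), THF, 0 °C → rt; aq NH4Cl
Reagents that add atoms: none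
Why: Barbier reaction, in which the allenylzinc species adds through a cyclic SE2' transition state to the strained, electrophilic ketone and so gives the homopropargylic rather than the allenic alcohol; no stereocentre is formed.

Step 2
Reactants: 4 3-(prop-2-yn-1-yl)oxetan-3-ol
Product: 5 2,5-dioxaspiro[3.4]oct-6-ene
Conditions: Mo(CO)6 (20 mol%), Et3N, Et2O, hν (350 nm), rt
Reagents that add atoms: none
Why: Endo-selective alkynol cycloisomerisation, in which the terminal alkyne rearranges on Mo(CO)5 to a vinylidene, the tertiary hydroxyl adds to its metal-bound carbon (5-endo overall) and amine-assisted proton transfer releases the 2,3-dihydrofuran under basic conditions that the oxetane tolerates; the product has a mirror plane.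

Step 3
Reactants: 5 2,5-dioxaspiro[3.4]oct-6-ene
Product: 7 2-(2,5-dioxaspiro[3.4]oct-6-en-6-yl)-4,4,5,5-tetramethyl-1,3,2-dioxaborolane, via 6-lithio-2,5-dioxaspiro[3.4]oct-6-ene 6 (not isolated)
Conditions: t-BuLi, THF, −78 → 0 °C; iPrOBpin, −78 °C → rt
Reagents that add atoms: 2-isopropoxy-4,4,5,5-tetramethyl-1,3,2-dioxaborolane, CC(C)OB1OC(C)(C)C(C)(C)O1
Why: Deprotonation of a cyclic enol ether at the vinylic C–H next to oxygen (future C9), followed by electrophilic borylation; oxetanes do not open with organolithiums unless a Lewis acid is present.

Step 4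
Reactants: 7 spiro dihydrofuranyl boronate; 8 β-damascone
Product: 9 (3R)-3-(2,5-dioxaspiro[3.4]oct-6-en-6-yl)-1-(2,6,6-trimethylcyclohex-1-en-1-yl)butan-1-one (9,10-seco compound with C8 R)
Conditions: [RhCl(C2H4)2]2 (2.5 mol%), (S)-BINAP (5.5 mol%), KOH (20 mol%), dioxane/H2O 10:1, 50 °C
Reagents that add atoms: none
Why: Hayashi–Miyaura asymmetric 1,4-addition, in which the alkenylrhodium species inserts only the unhindered crotonyl double bond (the tetrasubstituted ring alkene cannot bind) and the (S)-BINAP pocket exposes the α-si face of an (E)-acyclic enone, so the new C8–C9 bond sets C8 as R; the basic aqueous medium preserves enol ether and oxetane.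

Step 5
Reactants: 9 9,10-seco enol ether enone
Product: 10 (5S,8R,9R,10S)-9,13:14,16-diepoxy-15-norlabdan-6-one
Conditions: Fe(dibm)3 [iron tris(2,6-dimethylheptane-3,5-dionate), 20 mol%], PhSiH3 (slow addition), Na2HPO4, EtOH, 60 °C
Reagents that add atoms: none
Why: Metal-hydride hydrogen-atom-transfer reductive cyclisation (intramolecular Giese reaction), in which iron hydride delivers H to C11 of the electron-rich enol ether, the nucleophilic tertiary α-oxy radical at C9 adds 6-endo to the enone β-carbon C10, and the C5 radical is reduced to the enolate and protonated; a chair-like transition state with C17 equatorial fixes C10 (the other face would set C17 and C20 syn-diaxial), places the small ring C oxygen in the axial-like site eclipsing C7 and C11 in the equatorial-like site, and C5 is protonated from the α face opposite the C19 and C20 methyls to give the trans-decalone, which is also the thermodynamic epimer, while the phosphate buffer stops ethanolysis of the enol ether.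

Step 6
Reactants: 10 C6 ketone
Product: 11 (5S,6R,8R,9R,10S)-9,13:14,16-diepoxy-15-norlabdan-6-ol (axial 6β-alcohol)
Conditions: LiAlH4, THF, 0 °C; Rochelle salt work-up
Reagents that add atoms: none
Why: Hydride reduction of a hindered cyclohexanone, in which the β face of C6 is closed by the syn-axial C19 and C20 methyl groups, so hydride arrives from the α face and leaves the axial 6β (6R) alcohol; the 3,3-disubstituted oxetane is inert to LiAlH4 at this temperature.

Step 7
Reactants: 11 6β-alcohol
Product: 12 (5S,6R,8R,9R,10S)-6-acetoxy-9,13:14,16-diepoxy-15-norlabdane (C13 spiro-oxetane acetate)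
Conditions: Ac2O, DMAP, Et3N, CH2Cl2, 40 °C
Reagents that add atoms: acetic anhydride, CC(=O)OC(C)=O
Why: DMAP-catalysed acylation, warmed because the axial hydroxyl sits between two syn-axial methyl groups; the basic medium leaves oxetane and ring C untouched and no stereocentre is affected.

Step 8
Reactants: 12 C13 spiro-oxetane acetate; 13 benzyl diazoacetate
Product: 16 benzyl (13R,15S)-6β-acetoxy-9α,13:15,16-diepoxylabdane-15-carboxylate, via copper carbenoid 14 (not isolated), via oxonium ylide 15 (not isolated)
Conditions: (CuOTf)2·C6H6 (5 mol%), (S,S)-t-Bu-box (11 mol%), 4 Å MS, CH2Cl2, rt, 13 added by syringe pump over 12 h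
Reagents that add atoms: none
Why: Proposed new method: bis(oxazoline)-bound monovalent copper decomposes 13 to the electrophilic carbenoid 14, which is captured by the most basic and least shielded lone pair of 12, that of the oxetane oxygen (the ring C oxygen lies between two fully substituted carbons and the acetate carbonyl is a poor donor), to give the copper-associated oxonium ylide 15. A Stevens 1,2-shift then moves one oxetane methylene from oxygen to the ylide carbon, so O–C15 is made on capture and C14–C15 in the shift, and the release of about 20 kcal/mol of ring strain is what allows a primary carbon to migrate. The closest known reaction type is the copper- or rhodium-carbenoid ring expansion of oxetanes to tetrahydrofuran-2-carboxylates, already rendered enantioselective by chiral copper catalysts for 2-substituted oxetanes, whereas a choice between the two diastereotopic C–O bonds of a 3,3-spiro oxetane has not been shown. Ring D is closed by enlargement of the four-membered ring to five members inside the ylide, not by end-to-end cyclisation, so no other ring size can compete. C13 becomes stereogenic through the choice of methylene: the one syn to C10 across ring C must migrate, which is favoured by relief of its 1,3-contact with quaternary C10 and its C1/C20 substituents and should be reinforced by the matched ligand, which fixes configuration and rotamer of the copper-bound ylide carbon so that this C–O bond is the one aligned for the shift; C15 is set by the same ligand-controlled face (drawn 15S) and is erased later. Ylide formation must also outrun carbene dimerisation, which slow addition of 13 secures.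

Step 9
Reactants: 16 ring D benzyl ester
Product: 17 (13R,15S)-6β-acetoxy-9α,13:15,16-diepoxylabdane-15-carboxylic acid
Conditions: H2 (1 atm), 10% Pd/C, EtOAc, rt
Reagents that add atoms: none
Why: Catalytic hydrogenolysis of the benzylic C–O bond frees the acid under neutral conditions, so the C6 acetate stays in place and nothing else in 16 is reducible.

Step 10
Reactants: 17 C15 carboxylic acid
Product: 18 (13R)-6β,15-diacetoxy-9α,13:15,16-diepoxylabdane (both C15 epimers)
Conditions: Pb(OAc)4, pyridine, THF, 0 °C → rt
Reagents that add atoms: lead tetraacetate, CC(=O)O[Pb](OC(C)=O)(OC(C)=O)OC(C)=O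
Why: Oxidative decarboxylation by tetravalent lead, in which the lead carboxylate fragments to CO2 and the C15 α-alkoxy radical, which is oxidised at once to the ring D oxocarbenium ion and captured by acetate; the C15 configuration is lost while quaternary C13 is untouched.

Step 11
Reactants: 18 C15 acetate
Product: 19 (5S,6R,8R,9R,10S,13R)-6-acetoxy-9,13:15,16-diepoxylabd-14-ene (CNP0242014.1)
Conditions: TMSOTf, iPr2NEt (excess), CH2Cl2, −78 → −20 °C; Et3N then sat. aq NaHCO3; Et3N-deactivated silica
Reagents that add atoms: none
Why: Ionisation–deprotonation of a mixed acyl acetal (the silyl triflate/hindered amine conversion of acetals into enol ethers, needed because base alone does not expel acetate), in which TMSOTf removes only the anomeric C15 acetate, the oxocarbenium ion can lose a proton only from C14, and excess amine, low temperature and a basic quench protect the product, whose C13–O bond is allylic to the new enol ether and would otherwise ionise.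

## Compound list

1 | oxetan-3-one | O=C1COC1 | starting material
2 | propargyl bromide | C#CCBr | starting material
3 | allenylzinc bromide | C=C=C[Zn]Br | intermediate
4 | 3-(prop-2-yn-1-yl)oxetan-3-ol | C#CCC1(O)COC1 | intermediate
5 | 2,5-dioxaspiro[3.4]oct-6-ene | C1=CCC2(COC2)O1 | intermediate
6 | 6-lithio-2,5-dioxaspiro[3.4]oct-6-ene | [Li]C1=CCC2(COC2)O1 | intermediate
7 | 2-(2,5-dioxaspiro[3.4]oct-6-en-6-yl)-4,4,5,5-tetramethyl-1,3,2-dioxaborolane | CC1(C)OB(OC1(C)C)C1=CCC2(COC2)O1 | intermediate
8 | β-damascone | C/C=C/C(=O)C1=C(C)CCCC1(C)C | starting material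
9 | (3R)-3-(2,5-dioxaspiro[3.4]oct-6-en-6-yl)-1-(2,6,6-trimethylcyclohex-1-en-1-yl)butan-1-one | C[C@H](CC(=O)C1=C(C)CCCC1(C)C)C1=CCC2(COC2)O1 | intermediate
10 | (5S,8R,9R,10S)-9,13:14,16-diepoxy-15-norlabdan-6-one | O=C1C[C@@H](C)[C@]2(CCC3(COC3)O2)[C@@]2(C)CCCC(C)(C)[C@H]12 | intermediate
11 | (5S,6R,8R,9R,10S)-9,13:14,16-diepoxy-15-norlabdan-6-ol | O[C@@H]1C[C@@H](C)[C@]2(CCC3(COC3)O2)[C@@]2(C)CCCC(C)(C)[C@H]12 | intermediate
12 | C13 spiro-oxetane acetate | CC(=O)O[C@@H]1C[C@@H](C)[C@]2(CCC3(COC3)O2)[C@@]2(C)CCCC(C)(C)[C@H]12 | intermediate
13 | benzyl diazoacetate | [N-]=[N+]=CC(=O)OCc1ccccc1 | starting material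
14 | copper carbenoid (ligand and triflate omitted) | [Cu]=CC(=O)OCc1ccccc1 | intermediate
15 | oxetane oxonium ylide (copper omitted) | CC(=O)O[C@@H]1C[C@@H](C)[C@]2(CCC3(C[O+](C3)[CH-]C(=O)OCc3ccccc3)O2)[C@@]2(C)CCCC(C)(C)[C@H]12 | intermediate
16 | ring D tetrahydrofuran C15 benzyl ester | CC(=O)O[C@@H]1C[C@@H](C)[C@]2(CC[C@]3(C[C@@H](C(=O)OCc4ccccc4)OC3)O2)[C@@]2(C)CCCC(C)(C)[C@H]12 | intermediate
17 | ring D C15 carboxylic acid | CC(=O)O[C@@H]1C[C@@H](C)[C@]2(CC[C@]3(C[C@@H](C(=O)O)OC3)O2)[C@@]2(C)CCCC(C)(C)[C@H]12 | intermediate
18 | C15 acetate (C15 epimers) | CC(=O)O[C@@H]1C[C@@H](C)[C@]2(CC[C@]3(CC(OC(C)=O)OC3)O2)[C@@]2(C)CCCC(C)(C)[C@H]12 | intermediate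
19 | CNP0242014.1 | CC(=O)O[C@@H]1C[C@@H](C)[C@]2(CC[C@]3(C=COC3)O2)[C@@]2(C)CCCC(C)(C)[C@H]12 | target

## Step count and risks

Total step count: 11. Longest linear sequence: 11 steps, from oxetan-3-one.

**Step 8.**
- What may go wrong: the two diastereotopic C–O bonds may be poorly discriminated. Carbene dimerisation may outrun capture by the oxetane oxygen.
- Fallback: it sets out from 11 and returns at 18, and it replaces carbene insertion by nucleophilic oxetane opening with a C15 acyl-anion equivalent.
- 1,3-Dithiane is lithiated (n-BuLi, THF, −20 °C) to 2-lithio-1,3-dithiane F1.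
- F1 (three equivalents, the first consumed by the C6 hydroxyl) opens the oxetane of 11 with BF3·OEt2 at −78 °C. This gives the (13R)-C16 alcohol C15 dithiane F2.
- Selection here rests on the substrate alone, so the C13 epimers are separated by chromatography at this stage.
- MeI and CaCO3 in aqueous MeCN unmask the C15 aldehyde, which closes on the C16 hydroxyl to the C6-hydroxy C15 lactol F3.
- Ac2O, DMAP and pyridine acetylate both hydroxyls and give 18.

**Step 5.**
- What may go wrong: hydrogen may be delivered to the C9 radical before the slow closure onto the tetrasubstituted C10. The enol ether may also be solvolysed in ethanol.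
- Fallback: it sets out from 9 and returns at 10, and it generates the same radical by C–Se homolysis in an aprotic medium with a starved hydrogen donor.
- Benzeneselenol adds in the Markovnikov sense across C9=C11 (CH2Cl2, 0 °C) to give the C9 phenylselenyl ketal F4.
- Bu3SnH is added by syringe pump with AIBN in benzene at 80 °C. The C9 radical cyclises onto C10, and hydrogen abstraction at C5 gives 10. A brief NaOMe/MeOH treatment would equilibrate C5 if needed.

**Step 11.**
- What may go wrong: residual silyl triflate may open ring C at the allylic C13–O bond of the freshly formed enol ether, followed by aromatisation of ring D.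
- Fallback: it sets out from 18 and returns at 19, and it replaces cationic elimination by a syn-elimination run in amine-buffered medium.
- PhSeH with catalytic BF3·OEt2 (CH2Cl2, −78 °C) exchanges only the anomeric acetate and gives the C15 phenylselenide F5. Ring C is not yet allylic at this stage.
- One equivalent of mCPBA at −78 °C gives the C15 selenoxide F6.
- Addition of iPr2NH and warming to rt brings about syn-elimination toward C14, the only β-hydrogens, and gives 19.

## Further compounds

F1 | step 8 | 2-lithio-1,3-dithiane | [Li]C1SCCCS1
F2 | step 8 | (13R)-C16 alcohol C15 dithiane (C6 hydroxyl free) | O[C@@H]1C[C@@H](C)[C@]2(CC[C@](CO)(CC3SCCCS3)O2)[C@@]2(C)CCCC(C)(C)[C@H]12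
F3 | step 8 | C6-hydroxy C15 lactol | O[C@@H]1C[C@@H](C)[C@]2(CC[C@]3(CC(O)OC3)O2)[C@@]2(C)CCCC(C)(C)[C@H]12
F4 | step 5 | C9 phenylselenyl ketal of the seco enone | C[C@H](CC(=O)C1=C(C)CCCC1(C)C)C1([Se]c2ccccc2)CCC2(COC2)O1
F5 | step 11 | C15 phenylselenide | CC(=O)O[C@@H]1C[C@@H](C)[C@]2(CC[C@]3(CC([Se]c4ccccc4)OC3)O2)[C@@]2(C)CCCC(C)(C)[C@H]12
F6 | step 11 | C15 selenoxide | CC(=O)O[C@@H]1C[C@@H](C)[C@]2(CC[C@]3(CC([Se](=O)c4ccccc4)OC3)O2)[C@@]2(C)CCCC(C)(C)[C@H]12
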